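The numbers in the tables were generated by integration from invented constants.

At the last spring reading, 3.00 d, I read 3.0 % of Pdt against 27.1 % of Sdp, and I started from that pair.

the same everywhere: Sub 0.031 M

| flask | Cat | temperature | remark | time |
|---|---|---|---|---|
| spring | 16 µM | 20 °C | run made earlier |  |
| south-east | 31 µM | 20 °C |  | 10 d |
| south-west | 31 µM |  | at 20 °C until 50 h, from then on at −10 °C | 10 d |
| west | 31 µM | −10 °C |  | 10 d |

spring run (percent of the Sub charged)

| time / d | Pdt / % | Sdp / % |
|---|---|---|
| 0.250 | 3.7 | 2.2 |
| 0.417 | 3.4 | 2.2 |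
| 0.833 | 5.5 | 5.7 |
| 1.67 | 2.8 | 13.3 |
| 3.00 | 3.0 | 27.1 |

(each reading ± 1 percentage point)

- the earlier runs do not show what temperature does; that part of a forecast is a guess
- no earlier run changes the charge of Cat; that part of a forecast is a guess

* the flask with the highest share of Pdt in all that became Pdt or Sdp ("all alike" if they lie within 1.5 percentage points) (south-east / south-west / west / all alike)
* share of Pdt in all that became Pdt or Sdp, south-east
* share of Pdt in all that became Pdt or Sdp, south-west
* share of Pdt in all that became Pdt or Sdp, west

In the spring run the readings of c(Sdp) rose nearly in a straight line while those of c(Pdt) showed no trend, averaging 3.68 %. I therefore took Pdt for a pool that is fed and drained at once, in quasi-steady state. Its drain life τ, the pool divided by the rate at which Sdp appears, I read as 0.407 d, with the scatter of the readings on it. With a steady feed and a first-order drain, the feed cancels from the share s of Pdt in Pdt plus Sdp, so I solved both ends and joined them: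

short end, t ≪ τ: s = 1 − t/(2τ)
long end, t ≫ τ: s = τ/t
joined: s = (τ/t)(1 − exp(−t/τ))

For south-east the joined line gave 4.07 % as my upper bound, since a fading feed leaves a smaller pool, and I had no better lower bound than zero. For west the same figure was my lower bound, with τ unchanged by cold, and the upper bound was 100 %, with no drain at all. The runs show nothing of temperature, so I tightened this by my own guess that cold lengthens τ by a factor between 10 and 100:

west, τ × 10: s = 37.2 %
west, τ × 100: s = 88.7 %

The forecast named west, with 2 % for south-east, 5.5 % for south-west and 15 % for west. Its words were “I guess about a tenfold slowdown”. Its west figure stands lower than my bracket.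

The flasks gave 0.999 % for south-east, less than my upper bound, 17.8 % for south-west and 91.2 % for west, more than the top of my bracket, so west stood highest.

    Cat → Tsp (k = 0.00215 h⁻¹, Ea = 245 kJ mol⁻¹)
    Sub + Cat ⇌ Sub.Cat (K = 13.2 L mol⁻¹, k = 7590 L mol⁻¹ h⁻¹, Ea = 38.0 kJ mol⁻¹, ΔH = 13.0 kJ mol⁻¹)
    Sub.Cat ⇌ Cat + Pdt (K = 0.730 M, k = 37.6 h⁻¹, Ea = 86.0 kJ mol⁻¹, ΔH = −21.0 kJ mol⁻¹)
    Pdt → Sdp (k = 0.0956 h⁻¹, Ea = 103 kJ mol⁻¹)
    Cat → Zed (k = 3.09 × 10⁻⁵ h⁻¹, Ea = 115 kJ mol⁻¹)
    (constants at 20 °C)

In south-west, Sub fed Pdt and Pdt drained to Sdp for the 50 h at 20 °C: the joined line with τ gives 19.4 % for that moment, and the flask held 7.28 % of Pdt and 33.8 % of Sdp, a share of 17.7 %, and after the cooling these moved just to 7.53 % and 34.9 % by 10 d. In west, with 97.1 % of Sub left, Pdt reached 2.64 % and Sdp 0.254 %, and the short end, turned round on the share of 91.2 %, asks for a drain life of 57.0 d, which is 140 times τ.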